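**Assumption:** the target SMILES has no stereodescriptors and no stereogenic centre, and the 15-membered cyclophane is treated as conformationally mobile, so the route makes the achiral structure as drawn. This route is a paper design and has not been run.

## Retrosynthetic overview

1. Juglanin A ⇐ decarboxylation and MOM removal from macrocyclic β-keto esters ⇐ high-dilution Dieckmann macrocyclisation of an open diaryl-ether diester (C3 ester arm on ring A, C5 ester arm on ring B).
2. Either enolisation mode of the Dieckmann gives the same C-3 ketone after decarboxylation, so the key step has no regiochemical demand.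
3. Diester ⇐ hydrogenation of a dienoate ⇐ vinylogous HWE on a ring-B aldehyde.
4. Diaryl ether ⇐ early intermolecular SNAr (para-CHO-activated fluoroarene plus isovanillyl-type phenol), instead of the usual late Ullmann macro-etherification.
5. Ring order: both arenes are bought intact, the C–O biaryl ether bond is made first, and the 15-membered ring is closed last by C–C bond formation at the ketone.

## Route

**Step 1**
Reactants: 1, 3-fluoro-2-methoxyphenol
Product: 2, 4-fluoro-2-hydroxy-3-methoxybenzaldehyde
Conditions: MgCl2, Et3N, (CH2O)n, MeCN, reflux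
Reagents that add atoms: paraformaldehyde (as formaldehyde, C=O)
Why: Mg-phenoxide-directed ortho-formylation (Casnati–Skattebøl) is ortho-specific, and the only free ortho position is C-6, which gives the required CHO/OH/OMe/F 1,2,3,4-pattern.

**Step 2**
Reactants: 2, 4-fluoro-2-hydroxy-3-methoxybenzaldehyde
Product: 3, 4-fluoro-3-methoxy-2-(methoxymethoxy)benzaldehyde
Conditions: MOMCl, i-Pr2NEt, CH2Cl2, 0 °C→rt
Reagents that add atoms: chloromethyl methyl ether, COCCl
Why: Standard O-alkylation (MOM protection) removes the phenoxide that would otherwise deactivate the ring toward SNAr; MOM is stable to all later base, HWE and hydrogenation conditions.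

**Step 3**
Reactants: 4, 3-(3-hydroxy-4-methoxyphenyl)propanoic acid (dihydroisoferulic acid)
Product: 5, ethyl 3-(3-hydroxy-4-methoxyphenyl)propanoate
Conditions: EtOH, cat. H2SO4, reflux
Reagents that add atoms: ethanol, CCO
Why: Fischer esterification; the phenol is untouched and the ethyl ester matches the ester introduced in step 5.

**Step 4**
Reactants: 3, 4-fluoro-3-methoxy-2-(methoxymethoxy)benzaldehyde; 5, ethyl 3-(3-hydroxy-4-methoxyphenyl)propanoate
Product: 6, ethyl 3-{3-[4-formyl-2-methoxy-3-(methoxymethoxy)phenoxy]-4-methoxyphenyl}propanoate
Conditions: Cs2CO3, dry DMSO, 110 °C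
Reagents that add atoms: none (both partners are numbered reactants)
Why: SNAr of the phenoxide on a fluoride para to the aldehyde (Meisenheimer stabilisation by CHO); carbonate is too weak to enolise the ester, and the aldehyde has no α-hydrogens.

**Step 5**
Reactants: 6, the diaryl-ether aldehyde; 7, triethyl 4-phosphonocrotonate
Product: 8, ethyl (2E,4E)-5-{4-[5-(3-ethoxy-3-oxopropyl)-2-methoxyphenoxy]-3-methoxy-2-(methoxymethoxy)phenyl}penta-2,4-dienoate
Conditions: 7, LiHMDS, THF, −78 °C, then 6, −78 °C→rt
Reagents that add atoms: triethyl 4-phosphonocrotonate (7), CCOC(=O)/C=C/CP(=O)(OCC)OCC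
Why: Vinylogous Horner–Wadsworth–Emmons olefination adds the four-carbon ester arm in one step; the preformed phosphonate anion leaves the saturated ester alone, and alkene geometry is irrelevant because it is hydrogenated next.

**Step 6**
Reactants: 8, the dienoate
Product: 9, ethyl 5-{4-[5-(3-ethoxy-3-oxopropyl)-2-methoxyphenoxy]-3-methoxy-2-(methoxymethoxy)phenyl}pentanoate
Conditions: H2 (1 atm), 10% Pd/C, EtOAc, rt
Reagents that add atoms: none (H2 only)
Why: Catalytic hydrogenation saturates both conjugated C=C bonds; there are no benzyl groups or halides, and MOM, aryl ethers and esters are inert.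

**Step 7 (key step)**
Reactants: 9, the C3/C5 diester
Product: 10 and 11, regioisomeric 15-membered β-keto esters (racemic, not separated). 10 is MOM-protected juglanin A with CO2Et on C-4 of the bridge (α to the ketone, ring-B side); 11 has CO2Et on C-2 (α to the ketone, ring-A side).
Conditions: t-BuOK (4 equiv), THF, reflux, syringe-pump addition of 9 over 12 h (final ≤2 mM); AcOH quench
Reagents that add atoms: none
Why: Dieckmann condensation (intramolecular Claisen) under high dilution, a known reaction type for 14–17-membered carbocyclic ketones but untested on this cyclophane. Ring closure is driven by irreversible deprotonation of the β-keto ester, and both enolate modes lead to the same ketone after step 8. The new stereocentre is racemic and is destroyed in step 8.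

**Step 8**
Reactants: 10 and 11, the β-keto ester mixture
Product: 12, juglanin A
Conditions: (i) cat. conc. HCl, MeOH, 50 °C, then concentrate; (ii) 6 M HCl/AcOH (1:1), 100 °C
Reagents that add atoms: none
Why: Stage (i) removes the MOM acetal, with formaldehyde trapped as volatile dimethoxymethane. Stage (ii) is acid ester hydrolysis and β-keto acid decarboxylation, which avoids the base-induced retro-Claisen ring opening; aryl methyl ethers and the diaryl ether survive HCl/AcOH.

## Compound list

1 | 3-fluoro-2-methoxyphenol | COc1c(O)cccc1F | starting material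
2 | 4-fluoro-2-hydroxy-3-methoxybenzaldehyde | COc1c(O)c(C=O)ccc1F | intermediate
3 | 4-fluoro-3-methoxy-2-(methoxymethoxy)benzaldehyde | COCOc1c(C=O)ccc(F)c1OC | intermediate
4 | 3-(3-hydroxy-4-methoxyphenyl)propanoic acid | COc1ccc(CCC(=O)O)cc1O | starting material
5 | ethyl 3-(3-hydroxy-4-methoxyphenyl)propanoate | CCOC(=O)CCc1ccc(OC)c(O)c1 | intermediate
6 | ethyl 3-{3-[4-formyl-2-methoxy-3-(methoxymethoxy)phenoxy]-4-methoxyphenyl}propanoate | CCOC(=O)CCc1ccc(OC)c(Oc2ccc(C=O)c(OCOC)c2OC)c1 | intermediate
7 | triethyl 4-phosphonocrotonate | CCOC(=O)/C=C/CP(=O)(OCC)OCC | starting material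
8 | ethyl (2E,4E)-5-{4-[5-(3-ethoxy-3-oxopropyl)-2-methoxyphenoxy]-3-methoxy-2-(methoxymethoxy)phenyl}penta-2,4-dienoate | CCOC(=O)CCc1ccc(OC)c(Oc2ccc(/C=C/C=C/C(=O)OCC)c(OCOC)c2OC)c1 | intermediate
9 | ethyl 5-{4-[5-(3-ethoxy-3-oxopropyl)-2-methoxyphenoxy]-3-methoxy-2-(methoxymethoxy)phenyl}pentanoate | CCOC(=O)CCc1ccc(OC)c(Oc2ccc(CCCCC(=O)OCC)c(OCOC)c2OC)c1 | intermediate
10 | O-MOM juglanin A 4-carboxylic acid ethyl ester (racemic macrocyclic β-keto ester, CO2Et on ring-B side of ketone) | COc1ccc2cc1Oc1ccc(c(OCOC)c1OC)CCCC(C(=O)OCC)C(=O)CC2 | intermediate
11 | O-MOM juglanin A 2-carboxylic acid ethyl ester (racemic macrocyclic β-keto ester, CO2Et on ring-A side of ketone) | COc1ccc2cc1Oc1ccc(c(OCOC)c1OC)CCCCC(=O)C(C(=O)OCC)C2 | intermediate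
12 | juglanin A | COc1ccc2cc1Oc1ccc(c(O)c1OC)CCCCC(=O)CC2 | target

## Summary

**Total steps:** 8
**Longest linear sequence:** 7 (steps 1, 2, 4, 5, 6, 7, 8 from compound 1; step 3 is a one-step side branch)

**Three steps most likely to fail**

1. **Step 7, macro-Dieckmann.** Risks are oligomerisation and an unfavourable equilibrium for the meta,para-cyclophane. Fallback: close the ring by ring-closing metathesis instead. From 6, methylenate the aldehyde (Wittig) to the styrene and convert the ester arm to the but-3-enyl ketone (Weinreb amide, then but-3-enylMgBr). Grubbs II RCM forms C6=C7, followed by H2/Pd-C and MOM removal.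

2. **Step 4, SNAr.** The fluoroarene carries two donor oxygens, and the flanking OMe may slow substitution. Fallback: reverse the polarity with a Cu-mediated Chan–Lam coupling. Couple the ring-A arylboronic acid (Miyaura borylation of ethyl 3-(3-bromo-4-methoxyphenyl)propanoate) with 2,4-dihydroxy-3-methoxybenzaldehyde at its non-chelated 4-OH, then MOM-protect to rejoin the route at 6.

3. **Step 8, one-pot MOM removal and decarboxylation.** Risks are formaldehyde-derived aryl alkylation and incomplete hydrolysis of the hindered macrocyclic ester. Fallback: change the protecting-group plan. Use a benzyl ether in step 2 so it is cleaved during the step 6 hydrogenation, run the Dieckmann on the phenoxide with extra base, and finish with a neutral Krapcho dealkoxycarbonylation (LiCl, wet DMSO, 150 °C), so no acid or formaldehyde is involved.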